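**Plan**

1. Retrosynthesis: cut the C2–aryl bond of the flavanone (ring C) to give 7-silyloxy-8-prenylchromone and a chromen-6-ylboronic acid. Cut the pyran ring of the chromene at O1–C8a and C3–C4 to give 5-bromo-2-fluorobenzaldehyde and a C,O-dilithiated tert-butoxide unit. Cut C8–prenyl by a Claisen transform back to the 7-O-(1,1-dimethylallyl) ether of 7-hydroxychromone.
2. Enabling feature: in the chromene the arene carbon that bears the pyran oxygen (C8a) and the arene carbon that bears the vinylic CH (C4a) are ortho neighbours. With F on the first and CHO on the second the arene is a 1,3-dielectrophile, and the O1–C2(Me)2–C3 segment of the pyran ring is the matching 1,3-dinucleophile, so the ring closes in one [3+3] operation. The bromine para to fluorine later becomes the boron handle.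
3. Forward order: pyran ring of the chromene (step 1), its C3=C4 bond by loss of the helper hydroxyl (step 2), boronic acid (step 3). Separately, O-propargylation, semi-hydrogenation, Claisen rearrangement and silylation on the chromone (steps 4–7). The halves are joined by conjugate addition (step 8), then desilylation (step 9).
4. Stereochemistry: the single stereocentre, C2 (S), comes from catalyst control in the palladium/pyridine-oxazoline conjugate addition. The racemic carbinol made in step 1 is erased in step 2.

Key step: step 1

Assumption: compounds 1, 2 and 10 and both enantiomers of t-BuPyOx (4-tert-butyl-2-(pyridin-2-yl)-4,5-dihydrooxazole) are taken as purchasable. The (R)-ligand is expected to give the (2S)-flavanone by analogy with the facial sense of this catalyst on cyclic enones; the antipodal ligand would be used if the sense proved opposite.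

**Step 1**
Reactants: 1 5-bromo-2-fluorobenzaldehyde; 2 1-chloro-2-methylpropan-2-ol
Product: 5 6-bromo-2,2-dimethyl-3,4-dihydro-2H-chromen-4-ol (racemic), via dilithium 2-methyl-2-oxidopropan-1-ide 3 (not isolated), via dilithium 1-(5-bromo-2-fluorophenyl)-3-methylbutane-1,3-diolate 4 (not isolated)
Conditions: 2, n-BuLi (1.0 equiv), THF, −78 °C; LiC10H8 (lithium naphthalenide, 2.0 equiv), −78 °C; cannulate into 1, THF, −78 °C; then t-BuOK, DMPU, 65 °C; H2O
Reagents that add atoms: none
Why: Reductive lithiation of the C–Cl bond of the lithium alkoxide of 2 gives the C,O-dilithio reagent 3, whose CH2 carbanion (C3 of the future pyran) should add to the formyl carbon of 1 (C4) at −78 °C faster than it exchanges with the aryl bromide or loses lithium oxide, giving diolate 4; on warming with potassium counter-ions in a dipolar medium the tertiary alkoxide (O1) should attack the fluorine-bearing ring carbon (C8a) by addition–elimination and expel fluoride. The closest known reaction types are the addition of β-oxido organolithiums made from chlorohydrins to aldehydes and the intramolecular SNAr etherification of 2-fluoroaryl alkanols, run here as one [3+3] annulation of a C,O-1,3-dinucleophile onto a 1,3-dielectrophile. The pyran ring closes in a six-membered exo mode (6-exo-trig at the C8a=C8 bond) through a Meisenheimer-type transition state. The only new stereocentre, carbinol C4, is not controlled, forms as a racemate and is erased in step 2. The step needs chemoselectivity: carbonyl addition before ring closure (secured by temperature and inverse addition), fluoride and not bromide as the nucleofuge (secured by the far higher SNAr rate of C–F, helped a little by the para bromine, and by the absence of a transition metal), and the tertiary and not the secondary alkoxide as the nucleophile (secured by ring size, six against four).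

**Step 2**
Reactants: 5 6-bromo-2,2-dimethyl-3,4-dihydro-2H-chromen-4-ol
Product: 6 6-bromo-2,2-dimethyl-2H-chromene
Conditions: TsOH·H2O (5 mol %), toluene, reflux, azeotropic removal of water
Reagents that add atoms: none
Why: Acid-catalysed E1 dehydration of the benzylic alcohol, whose cation at C4 is stabilised by the ortho ring oxygen and can lose a proton only from C3 because C2 is quaternary, so the C3=C4 bond forms regiospecifically.

**Step 3**
Reactants: 6 6-bromo-2,2-dimethyl-2H-chromene
Product: 9 (2,2-dimethyl-2H-chromen-6-yl)boronic acid, via (2,2-dimethyl-2H-chromen-6-yl)lithium 7 (not isolated), via lithium triisopropoxy(2,2-dimethyl-2H-chromen-6-yl)borate 8 (not isolated)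
Conditions: n-BuLi, THF, −78 °C; B(Oi-Pr)3, −78 °C to rt; 1 M HCl
Reagents that add atoms: triisopropyl borate, CC(C)OB(OC(C)C)OC(C)C; water, O
Why: Bromine–lithium exchange, trapping of the aryllithium with a borate ester and hydrolysis is the standard route to arylboronic acids, and the styrenic alkene and the aryl ether are inert to n-BuLi at −78 °C.

**Step 4**
Reactants: 10 7-hydroxy-4H-chromen-4-one
Product: 11 7-[(2-methylbut-3-yn-2-yl)oxy]-4H-chromen-4-one
Conditions: 3-chloro-3-methylbut-1-yne, DBU, CuCl2·2H2O (1 mol %), MeCN, 0 °C to rt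
Reagents that add atoms: 3-chloro-3-methylbut-1-yne, C#CC(C)(C)Cl
Why: Copper-catalysed propargylic substitution of a tertiary propargyl chloride by a phenol gives aryl 1,1-dimethylpropargyl ethers and works well with acidic, electron-poor phenols such as 10.

**Step 5**
Reactants: 11 7-[(2-methylbut-3-yn-2-yl)oxy]-4H-chromen-4-one
Product: 12 7-[(2-methylbut-3-en-2-yl)oxy]-4H-chromen-4-one
Conditions: H2 (1 atm), Pd/CaCO3 poisoned with Pb(OAc)2, quinoline, EtOAc, rt
Reagents that add atoms: none
Why: Semi-hydrogenation of a terminal alkyne over lead-poisoned palladium stops at the alkene, and the vinylogous-ester C2=C3 bond of the chromone should not be reduced under these conditions.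

**Step 6**
Reactants: 12 7-[(2-methylbut-3-en-2-yl)oxy]-4H-chromen-4-one
Product: 14 7-hydroxy-8-(3-methylbut-2-en-1-yl)-4H-chromen-4-one, via 8-(3-methylbut-2-en-1-yl)-8H-chromene-4,7-dione 13 (not isolated)
Conditions: N,N-diethylaniline, 130 °C
Reagents that add atoms: none
Why: Aromatic Claisen rearrangement ([3,3]) of the 1,1-dimethylallyl ether should deliver the allyl terminus to C8, the ortho position joined to C7 by the bond of higher double-bond character in the benzopyranone (the usual preference of 7-allyloxy-chromones and -coumarins), and dienone 13 tautomerises to the phenol carrying the normal prenyl group.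

**Step 7**
Reactants: 14 7-hydroxy-8-(3-methylbut-2-en-1-yl)-4H-chromen-4-one
Product: 15 7-[(tert-butyldimethylsilyl)oxy]-8-(3-methylbut-2-en-1-yl)-4H-chromen-4-one
Conditions: t-BuMe2SiCl, imidazole, DMF, rt
Reagents that add atoms: tert-butyldimethylsilyl chloride, CC(C)(C)[Si](C)(C)Cl
Why: Standard silylation of a phenol, which masks the acidic hydroxyl during the palladium-catalysed step and can later be removed without base.

**Step 8**
Reactants: 15 7-[(tert-butyldimethylsilyl)oxy]-8-(3-methylbut-2-en-1-yl)-4H-chromen-4-one; 9 (2,2-dimethyl-2H-chromen-6-yl)boronic acid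
Product: 16 (2S)-7-[(tert-butyldimethylsilyl)oxy]-2-(2,2-dimethyl-2H-chromen-6-yl)-8-(3-methylbut-2-en-1-yl)-2,3-dihydro-4H-chromen-4-one
Conditions: 9 (2 equiv), Pd(OCOCF3)2 (5 mol %), (R)-t-BuPyOx (6 mol %), NH4PF6 (30 mol %), H2O (5 equiv), ClCH2CH2Cl, 60 °C
Reagents that add atoms: none
Why: Enantioselective 1,4-addition of an arylboronic acid to a chromone by the cationic divalent palladium complex formed from Pd(OCOCF3)2 and the pyridine-oxazoline ligand, in which the aryl–palladium species inserts the C2=C3 bond on the enone face left open by the tert-butyl group and water protonates the palladium enolate, so the ligand configuration should set C2 as (S) while the cis-disubstituted chromene and trisubstituted prenyl alkenes are poor insertion partners.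

**Step 9**
Reactants: 16 (2S)-7-[(tert-butyldimethylsilyl)oxy]-2-(2,2-dimethyl-2H-chromen-6-yl)-8-(3-methylbut-2-en-1-yl)-2,3-dihydro-4H-chromen-4-one
Product: 17 (2S)-2-(2,2-dimethyl-2H-chromen-6-yl)-7-hydroxy-8-(3-methylbut-2-en-1-yl)-2,3-dihydro-4H-chromen-4-one
Conditions: Bu4NF, AcOH, THF, 0 °C
Reagents that add atoms: none
Why: Fluoride cleavage of the aryl silyl ether buffered with acetic acid keeps the medium near neutral, so the flavanone should not open to the chalcone (retro-oxa-Michael) and C2 should keep its configuration.

**Compound list**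

1 | 5-bromo-2-fluorobenzaldehyde | O=Cc1cc(Br)ccc1F | starting material
2 | 1-chloro-2-methylpropan-2-ol | CC(C)(O)CCl | starting material
3 | dilithium 2-methyl-2-oxidopropan-1-ide | [Li]CC(C)(C)O[Li] | intermediate
4 | dilithium 1-(5-bromo-2-fluorophenyl)-3-methylbutane-1,3-diolate (racemic) | [Li]OC(CC(C)(C)O[Li])c1cc(Br)ccc1F | intermediate
5 | 6-bromo-2,2-dimethyl-3,4-dihydro-2H-chromen-4-ol (racemic) | CC1(C)CC(O)c2cc(Br)ccc2O1 | intermediate
6 | 6-bromo-2,2-dimethyl-2H-chromene | CC1(C)C=Cc2cc(Br)ccc2O1 | intermediate
7 | (2,2-dimethyl-2H-chromen-6-yl)lithium | [Li]c1ccc2c(c1)C=CC(C)(C)O2 | intermediate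
8 | lithium triisopropoxy(2,2-dimethyl-2H-chromen-6-yl)borate | [Li+].CC(C)O[B-](OC(C)C)(OC(C)C)c1ccc2c(c1)C=CC(C)(C)O2 | intermediate
9 | (2,2-dimethyl-2H-chromen-6-yl)boronic acid | CC1(C)C=Cc2cc(B(O)O)ccc2O1 | intermediate
10 | 7-hydroxy-4H-chromen-4-one | O=c1ccoc2cc(O)ccc12 | starting material
11 | 7-[(2-methylbut-3-yn-2-yl)oxy]-4H-chromen-4-one | C#CC(C)(C)Oc1ccc2c(c1)occc2=O | intermediate
12 | 7-[(2-methylbut-3-en-2-yl)oxy]-4H-chromen-4-one | C=CC(C)(C)Oc1ccc2c(c1)occc2=O | intermediate
13 | 8-(3-methylbut-2-en-1-yl)-8H-chromene-4,7-dione (racemic) | CC(C)=CCC1C(=O)C=CC2=C1OC=CC2=O | intermediate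
14 | 7-hydroxy-8-(3-methylbut-2-en-1-yl)-4H-chromen-4-one | CC(C)=CCc1c(O)ccc2c1occc2=O | intermediate
15 | 7-[(tert-butyldimethylsilyl)oxy]-8-(3-methylbut-2-en-1-yl)-4H-chromen-4-one | CC(C)=CCc1c(O[Si](C)(C)C(C)(C)C)ccc2c1occc2=O | intermediate
16 | (2S)-7-[(tert-butyldimethylsilyl)oxy]-2-(2,2-dimethyl-2H-chromen-6-yl)-8-(3-methylbut-2-en-1-yl)-2,3-dihydro-4H-chromen-4-one | CC(C)=CCc1c(O[Si](C)(C)C(C)(C)C)ccc2c1O[C@H](c1ccc3c(c1)C=CC(C)(C)O3)CC2=O | intermediate
17 | (2S)-2-(2,2-dimethyl-2H-chromen-6-yl)-7-hydroxy-8-(3-methylbut-2-en-1-yl)-2,3-dihydro-4H-chromen-4-one | CC(C)=CCc1c(O)ccc2c1O[C@H](c1ccc3c(c1)C=CC(C)(C)O3)CC2=O | target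

**Step count**

Total: 9 steps. Longest linear sequence: 6 steps (10 to 17, steps 4–9); the other branch (1 to 17) runs through steps 1, 2, 3, 8 and 9.

**Steps most likely to fail**

Step 1. What may go wrong: bromine–lithium exchange or loss of lithium oxide from 3 before the carbonyl addition, or a ring closure that stalls because the fluoroarene of 4 is only weakly activated once the formyl group has been consumed. Fallback from compound 1 to compound 6, in which the order of the two bond formations is reversed and the alkene is made by metathesis: the potassium alkoxide of 2-methylbut-3-en-2-ol (KH, THF, 0 °C) should displace fluoride from 1 while the ortho formyl group still activates the ring, giving 5-bromo-2-[(2-methylbut-3-en-2-yl)oxy]benzaldehyde F1. Wittig methylenation (Ph3P=CH2 from Ph3PCH3Br and t-BuOK, THF, 0 °C) should give 4-bromo-2-ethenyl-1-[(2-methylbut-3-en-2-yl)oxy]benzene F2. Ring-closing metathesis with the second-generation Grubbs catalyst (CH2Cl2, 40 °C) should then close the C3=C4 bond with loss of ethylene and give 6.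

Step 8. What may go wrong: slow insertion into the electron-rich, ortho-substituted chromone, protodeboronation of the electron-rich boronic acid, or insufficient facial selectivity. Fallback from compound 15 (with 9) to compound 16, in which the addition is run without asymmetric induction and the enantiomer is secured by kinetic resolution: Pd(OCOCF3)2 with 2,2′-bipyridine under otherwise similar conditions should give the racemic silyl ether, 7-[(tert-butyldimethylsilyl)oxy]-2-(2,2-dimethyl-2H-chromen-6-yl)-8-(3-methylbut-2-en-1-yl)-2,3-dihydro-4H-chromen-4-one (racemic) F3. Asymmetric transfer hydrogenation with RuCl(p-cymene)[(R,R)-TsDPEN] (or its antipode, whichever consumes the (2R)-ketone faster), HCO2H/Et3N, stopped near half conversion, should reduce the (2R)-ketone to the cis alcohol (2R,4R)-7-[(tert-butyldimethylsilyl)oxy]-2-(2,2-dimethyl-2H-chromen-6-yl)-8-(3-methylbut-2-en-1-yl)-3,4-dihydro-2H-chromen-4-ol F4 and leave the (2S)-ketone 16, to be separated by chromatography.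

Step 6. What may go wrong: migration to C6 instead of C8, ionisation of the tertiary allylic ether back to the phenol, or further cyclisation of the ortho-prenylphenol at the temperature of the rearrangement. Fallback from compound 10 to compound 15, in which the prenyl group is introduced by cross-coupling at a halogen placed on C8: iodination of 10 (I2, KI, aqueous NH3, 0 °C), directed to the position between the two oxygens, should give 7-hydroxy-8-iodo-4H-chromen-4-one F5. Silylation (t-BuMe2SiCl, imidazole, DMF) should give 7-[(tert-butyldimethylsilyl)oxy]-8-iodo-4H-chromen-4-one F6. Stille coupling with tributyl(3-methylbut-2-en-1-yl)stannane (Pd(PPh3)4, DMF, 80 °C) should give 15.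

**Further compounds**

F1 | step 1 | 5-bromo-2-[(2-methylbut-3-en-2-yl)oxy]benzaldehyde | C=CC(C)(C)Oc1ccc(Br)cc1C=O
F2 | step 1 | 4-bromo-2-ethenyl-1-[(2-methylbut-3-en-2-yl)oxy]benzene | C=CC(C)(C)Oc1ccc(Br)cc1C=C
F3 | step 8 | 7-[(tert-butyldimethylsilyl)oxy]-2-(2,2-dimethyl-2H-chromen-6-yl)-8-(3-methylbut-2-en-1-yl)-2,3-dihydro-4H-chromen-4-one (racemic) | CC(C)=CCc1c(O[Si](C)(C)C(C)(C)C)ccc2c1OC(c1ccc3c(c1)C=CC(C)(C)O3)CC2=O
F4 | step 8 | (2R,4R)-7-[(tert-butyldimethylsilyl)oxy]-2-(2,2-dimethyl-2H-chromen-6-yl)-8-(3-methylbut-2-en-1-yl)-3,4-dihydro-2H-chromen-4-ol | CC(C)=CCc1c(O[Si](C)(C)C(C)(C)C)ccc2c1O[C@@H](c1ccc3c(c1)C=CC(C)(C)O3)C[C@H]2O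
F5 | step 6 | 7-hydroxy-8-iodo-4H-chromen-4-one | O=c1ccoc2c(I)c(O)ccc12
F6 | step 6 | 7-[(tert-butyldimethylsilyl)oxy]-8-iodo-4H-chromen-4-one | CC(C)(C)[Si](C)(C)Oc1ccc2c(c1I)occc2=O
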